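**Retrosynthetic overview**

- Target 29 comes from its octadecamethyl ether 28 by global O-demethylation. Compound 28 is cut at the ring C C6–O–ring D C1 ether into phenol 13 (rings A–C) and aryl bromide 27 (rings D–G), joined by copper-catalysed C–O coupling.
- The feature used is in ring B: its C4–OH is para to C1 (the ether carbon to ring A) and ortho to C5 (the ether carbon to ring C). A formyl group at C4 therefore activates both carbons for SNAr and is then turned into that hydroxyl by Baeyer–Villiger oxidation. Ring F repeats the pattern (C4–OH para to C1–O–ring E, ortho to C5–O–ring G).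
- Phenol 13 comes from aldehyde 9, made in one pot from 2,4,6-trimethoxyphenol 6, 2,4-difluoro-6-methoxybenzaldehyde 7 and phenol 5. Bromide 27 comes the same way from 21, 7 and 3,4,5-trimethoxyphenol 22. Ring D comes from fluoroaldehyde 16, whose formyl group (the future ring D C3–OH) activates C4–F toward 5 and whose bromine marks C1.
- No ring is formed, since all seven benzene rings are bought. The ether bonds are made in the order A–B and B–C (step 4), D–E (step 9), E–F and F–G (step 13), C–D (step 16). Phenol 5 serves as both ring C and ring E, and the target has no stereocenter.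

Key step: step 4

Assumption: all hydroxyls are carried as methyl ethers to the end, and 2,3,4-trimethoxyphenol, 2,4,6-trimethoxyphenol, 2,4-difluoro-6-methoxybenzaldehyde, 3,4,5-trimethoxyphenol and 4-bromo-1-fluoro-2-methoxybenzene are taken as catalogue compounds.

**Route**

Step 1
Reactants: 1 2,3,4-trimethoxyphenol
Product: 2 2-hydroxy-3,4,5-trimethoxybenzaldehyde
Conditions: MgCl2, Et3N, (CH2O)n, MeCN, reflux; aq. HCl
Reagents that add atoms: paraformaldehyde (as formaldehyde), C=O
Why: Magnesium phenoxide-directed ortho-formylation (Casnati–Skattebøl reaction) can only go to C6, the single free ortho position, because the para position carries OMe.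

Step 2
Reactants: 2 2-hydroxy-3,4,5-trimethoxybenzaldehyde
Product: 3 2-(benzyloxy)-3,4,5-trimethoxybenzaldehyde
Conditions: BnBr, K2CO3, DMF, 50 °C
Reagents that add atoms: benzyl bromide, BrCc1ccccc1
Why: Williamson ether synthesis on the salicylaldehyde phenoxide installs a benzyl group that can later be removed by hydrogenolysis or by BCl3 without touching methyl ethers.

Step 3
Reactants: 3 2-(benzyloxy)-3,4,5-trimethoxybenzaldehyde
Product: 5 2-(benzyloxy)-3,4,5-trimethoxyphenol, via aryl formate 4 (not isolated)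
Conditions: mCPBA, CH2Cl2, 0 °C to rt; then K2CO3 (cat.), MeOH, rt
Reagents that add atoms: mCPBA, OOC(=O)c1cccc(Cl)c1
Why: In this Baeyer–Villiger oxidation the electron-rich aryl group (ortho OBn, para OMe) should migrate in preference to hydride, and methanolysis of the formate frees the phenol next to the ring hydrogen.

Step 4
Reactants: 6 2,4,6-trimethoxyphenol; 7 2,4-difluoro-6-methoxybenzaldehyde; 5 2-(benzyloxy)-3,4,5-trimethoxyphenol
Product: 9 2-[2-(benzyloxy)-3,4,5-trimethoxyphenoxy]-6-methoxy-4-(2,4,6-trimethoxyphenoxy)benzaldehyde, via fluoro monoether 8 (not isolated)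
Conditions: 6, 7, Cs2CO3, DMF, 0 °C to rt; then 5, Cs2CO3, 90 °C
Reagents that add atoms: none
Why: Both ether bonds form by addition–elimination (SNAr): a cesium phenoxide adds to a fluorine-bearing carbon, the Meisenheimer anion is stabilised by delocalisation onto the formyl oxygen (C4 is para and C2 is ortho to C1–CHO), and fluoride leaves. The closest known reaction type is the stepwise SNAr etherification of 2,4-difluorobenzaldehydes with two different phenols, followed by oxidative conversion of the formyl group into a phenol. No ring is closed and no stereocenter is created. The step needs site order, para fluorine before ortho fluorine: the phenoxide of 6, flanked by two methoxy groups, should reach only the open C4–F (hydrogen on both sides) at or below room temperature, while C2–F lies beside the formyl group and, once the para aryloxy donor is in place, should react only at 90 °C with the less hindered phenoxide of 5. The 6-OMe group is meta to both fluorines and so deactivates neither, one equivalent of 6 limits double substitution, and fluoride is displaced much faster than aryloxide, which should keep the first ether from exchanging in the hot stage.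

Step 5
Reactants: 9 2-[2-(benzyloxy)-3,4,5-trimethoxyphenoxy]-6-methoxy-4-(2,4,6-trimethoxyphenoxy)benzaldehyde
Product: 11 2-[2-(benzyloxy)-3,4,5-trimethoxyphenoxy]-6-methoxy-4-(2,4,6-trimethoxyphenoxy)phenol, via aryl formate 10 (not isolated)
Conditions: mCPBA, CH2Cl2, 0 °C to rt; then K2CO3 (cat.), MeOH, rt
Reagents that add atoms: mCPBA, OOC(=O)c1cccc(Cl)c1
Why: Baeyer–Villiger oxidation of the 2,4,6-trioxygenated benzaldehyde proceeds by aryl migration and turns the activating formyl group into the ring B C4 oxygen; near-stoichiometric peracid at low temperature should spare the other electron-rich rings.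

Step 6
Reactants: 11 2-[2-(benzyloxy)-3,4,5-trimethoxyphenoxy]-6-methoxy-4-(2,4,6-trimethoxyphenoxy)phenol
Product: 12 2-(benzyloxy)-1-[2,3-dimethoxy-5-(2,4,6-trimethoxyphenoxy)phenoxy]-3,4,5-trimethoxybenzene
Conditions: MeI, K2CO3, DMF, rt
Reagents that add atoms: iodomethane, CI
Why: Williamson methylation caps the ring B C4 phenol so that the ring C oxygen is the only nucleophile in the later union.

Step 7
Reactants: 12 2-(benzyloxy)-1-[2,3-dimethoxy-5-(2,4,6-trimethoxyphenoxy)phenoxy]-3,4,5-trimethoxybenzene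
Product: 13 6-[2,3-dimethoxy-5-(2,4,6-trimethoxyphenoxy)phenoxy]-2,3,4-trimethoxyphenol
Conditions: H2 (1 atm), 10% Pd/C, EtOAc/MeOH, rt
Reagents that add atoms: none
Why: Hydrogenolysis of the benzyl ether leaves methyl and diaryl ethers untouched and frees the hindered ring C C6–OH.

Step 8
Reactants: 14 4-bromo-1-fluoro-2-methoxybenzene
Product: 16 5-bromo-2-fluoro-3-methoxybenzaldehyde, via aryllithium 15 (not isolated)
Conditions: LDA, THF, −78 °C; then DMF, −78 to 0 °C; aq. HCl
Reagents that add atoms: N,N-dimethylformamide, CN(C)C=O; lithium diisopropylamide, [Li]N(C(C)C)C(C)C (lithium of 15 only)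
Why: In this directed ortho-metalation fluorine is the strongest acidifying substituent, so the amide base should remove the proton next to it at −78 °C without bromine–lithium exchange, and DMF formylates the aryllithium.

Step 9
Reactants: 16 5-bromo-2-fluoro-3-methoxybenzaldehyde; 5 2-(benzyloxy)-3,4,5-trimethoxyphenol
Product: 17 2-[2-(benzyloxy)-3,4,5-trimethoxyphenoxy]-5-bromo-3-methoxybenzaldehyde
Conditions: K2CO3, DMF, 80 °C
Reagents that add atoms: none
Why: SNAr (addition–elimination) at the fluorine ortho to the formyl group forms the ring D C4–O–ring E C1 ether, while the bromine, meta to the formyl group, is not activated and stays.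

Step 10
Reactants: 17 2-[2-(benzyloxy)-3,4,5-trimethoxyphenoxy]-5-bromo-3-methoxybenzaldehyde
Product: 19 2-[2-(benzyloxy)-3,4,5-trimethoxyphenoxy]-5-bromo-3-methoxyphenol, via aryl formate 18 (not isolated)
Conditions: mCPBA, CH2Cl2, 0 °C to rt; then K2CO3 (cat.), MeOH, rt
Reagents that add atoms: mCPBA, OOC(=O)c1cccc(Cl)c1
Why: Baeyer–Villiger oxidation with aryl migration assisted by the ortho aryloxy donor, as is usual for 2-alkoxy- and 2-aryloxybenzaldehydes, turns the formyl group into the second oxygen flanking ring D C4.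

Step 11
Reactants: 19 2-[2-(benzyloxy)-3,4,5-trimethoxyphenoxy]-5-bromo-3-methoxyphenol
Product: 20 2-(benzyloxy)-1-(4-bromo-2,6-dimethoxyphenoxy)-3,4,5-trimethoxybenzene
Conditions: MeI, K2CO3, DMF, rt
Reagents that add atoms: iodomethane, CI
Why: Williamson methylation of the free phenol gives the symmetrical 4-bromo-2,6-dimethoxyphenyl ring D.

Step 12
Reactants: 20 2-(benzyloxy)-1-(4-bromo-2,6-dimethoxyphenoxy)-3,4,5-trimethoxybenzene
Product: 21 6-(4-bromo-2,6-dimethoxyphenoxy)-2,3,4-trimethoxyphenol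
Conditions: BCl3, C6HMe5, CH2Cl2, −78 °C; then H2O
Reagents that add atoms: none
Why: Lewis acid debenzylation with pentamethylbenzene as benzyl cation scavenger cleaves the aryl benzyl ether at −78 °C, where aryl methyl ethers survive, and it spares the aryl bromide that hydrogenolysis would reduce.

Step 13
Reactants: 21 6-(4-bromo-2,6-dimethoxyphenoxy)-2,3,4-trimethoxyphenol; 7 2,4-difluoro-6-methoxybenzaldehyde; 22 3,4,5-trimethoxyphenol
Product: 24 4-[6-(4-bromo-2,6-dimethoxyphenoxy)-2,3,4-trimethoxyphenoxy]-2-methoxy-6-(3,4,5-trimethoxyphenoxy)benzaldehyde, via fluoro monoether 23 (not isolated)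
Conditions: 21, 7, Cs2CO3, DMF, rt to 40 °C; then 22, Cs2CO3, 90 °C
Reagents that add atoms: none
Why: This is the sequential SNAr of step 4 applied to ring F: the hindered ring E phenoxide should take the para fluorine at low temperature and 3,4,5-trimethoxyphenoxide the ortho fluorine on heating, while the unactivated aryl bromide is inert.

Step 14
Reactants: 24 4-[6-(4-bromo-2,6-dimethoxyphenoxy)-2,3,4-trimethoxyphenoxy]-2-methoxy-6-(3,4,5-trimethoxyphenoxy)benzaldehyde
Product: 26 4-[6-(4-bromo-2,6-dimethoxyphenoxy)-2,3,4-trimethoxyphenoxy]-2-methoxy-6-(3,4,5-trimethoxyphenoxy)phenol, via aryl formate 25 (not isolated)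
Conditions: mCPBA, CH2Cl2, 0 °C to rt; then K2CO3 (cat.), MeOH, rt
Reagents that add atoms: mCPBA, OOC(=O)c1cccc(Cl)c1
Why: Baeyer–Villiger oxidation of the electron-rich 2,4,6-trioxygenated benzaldehyde by aryl migration gives the ring F C4 oxygen, and the aryl bromide is unaffected by peracid.

Step 15
Reactants: 26 4-[6-(4-bromo-2,6-dimethoxyphenoxy)-2,3,4-trimethoxyphenoxy]-2-methoxy-6-(3,4,5-trimethoxyphenoxy)phenol
Product: 27 1-(4-bromo-2,6-dimethoxyphenoxy)-2-[3,4-dimethoxy-5-(3,4,5-trimethoxyphenoxy)phenoxy]-3,4,5-trimethoxybenzene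
Conditions: MeI, K2CO3, DMF, rt
Reagents that add atoms: iodomethane, CI
Why: Williamson methylation removes the only phenol of the ring D–G unit, so that in the union it can act solely as the electrophile.

Step 16
Reactants: 13 6-[2,3-dimethoxy-5-(2,4,6-trimethoxyphenoxy)phenoxy]-2,3,4-trimethoxyphenol; 27 1-(4-bromo-2,6-dimethoxyphenoxy)-2-[3,4-dimethoxy-5-(3,4,5-trimethoxyphenoxy)phenoxy]-3,4,5-trimethoxybenzene
Product: 28 octadecamethyl ether of the target (rings A–G joined, every hydroxyl as OMe)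
Conditions: CuI (20 mol%), picolinic acid (40 mol%), K3PO4, DMSO, 100 °C, argon
Reagents that add atoms: none
Why: In this Ullmann-type copper-catalysed O-arylation the bromide on ring D has hydrogen at both ortho positions, so the steric demand lies only on the phenoxide, a pairing that the CuI/picolinic acid system is known to handle.

Step 17
Reactants: 28 octadecamethyl ether of the target
Product: 29 CNP0137585.0 (heptameric phlorotannin with eighteen free hydroxyls, target)
Conditions: BBr3 (about 2 equiv per OMe), CH2Cl2, −78 °C to rt; then H2O, argon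
Reagents that add atoms: none
Why: In this Lewis acid ether cleavage BBr3 complexes each methoxy oxygen and bromide removes the methyl group by SN2, whereas the diaryl ether bonds offer no sp3 carbon for attack and should persist.

**Compound list**

1 | 2,3,4-trimethoxyphenol | COc1ccc(O)c(OC)c1OC | starting material
2 | 2-hydroxy-3,4,5-trimethoxybenzaldehyde | COc1cc(C=O)c(O)c(OC)c1OC | intermediate
3 | 2-(benzyloxy)-3,4,5-trimethoxybenzaldehyde | COc1cc(C=O)c(OCc2ccccc2)c(OC)c1OC | intermediate
4 | 2-(benzyloxy)-3,4,5-trimethoxyphenyl formate | COc1cc(OC=O)c(OCc2ccccc2)c(OC)c1OC | intermediate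
5 | 2-(benzyloxy)-3,4,5-trimethoxyphenol (ring C and ring E unit) | COc1cc(O)c(OCc2ccccc2)c(OC)c1OC | intermediate
6 | 2,4,6-trimethoxyphenol | COc1cc(OC)c(O)c(OC)c1 | starting material
7 | 2,4-difluoro-6-methoxybenzaldehyde | COc1cc(F)cc(F)c1C=O | starting material
8 | 2-fluoro-6-methoxy-4-(2,4,6-trimethoxyphenoxy)benzaldehyde | COc1cc(OC)c(Oc2cc(F)c(C=O)c(OC)c2)c(OC)c1 | intermediate
9 | 2-[2-(benzyloxy)-3,4,5-trimethoxyphenoxy]-6-methoxy-4-(2,4,6-trimethoxyphenoxy)benzaldehyde | COc1cc(OC)c(Oc2cc(OC)c(C=O)c(Oc3cc(OC)c(OC)c(OC)c3OCc3ccccc3)c2)c(OC)c1 | intermediate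
10 | 2-[2-(benzyloxy)-3,4,5-trimethoxyphenoxy]-6-methoxy-4-(2,4,6-trimethoxyphenoxy)phenyl formate | COc1cc(OC)c(Oc2cc(OC)c(OC=O)c(Oc3cc(OC)c(OC)c(OC)c3OCc3ccccc3)c2)c(OC)c1 | intermediate
11 | 2-[2-(benzyloxy)-3,4,5-trimethoxyphenoxy]-6-methoxy-4-(2,4,6-trimethoxyphenoxy)phenol | COc1cc(OC)c(Oc2cc(OC)c(O)c(Oc3cc(OC)c(OC)c(OC)c3OCc3ccccc3)c2)c(OC)c1 | intermediate
12 | 2-(benzyloxy)-1-[2,3-dimethoxy-5-(2,4,6-trimethoxyphenoxy)phenoxy]-3,4,5-trimethoxybenzene | COc1cc(OC)c(Oc2cc(OC)c(OC)c(Oc3cc(OC)c(OC)c(OC)c3OCc3ccccc3)c2)c(OC)c1 | intermediate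
13 | 6-[2,3-dimethoxy-5-(2,4,6-trimethoxyphenoxy)phenoxy]-2,3,4-trimethoxyphenol | COc1cc(OC)c(Oc2cc(OC)c(OC)c(Oc3cc(OC)c(OC)c(OC)c3O)c2)c(OC)c1 | intermediate
14 | 4-bromo-1-fluoro-2-methoxybenzene | COc1cc(Br)ccc1F | starting material
15 | (5-bromo-2-fluoro-3-methoxyphenyl)lithium | [Li]c1cc(Br)cc(OC)c1F | intermediate
16 | 5-bromo-2-fluoro-3-methoxybenzaldehyde | COc1cc(Br)cc(C=O)c1F | intermediate
17 | 2-[2-(benzyloxy)-3,4,5-trimethoxyphenoxy]-5-bromo-3-methoxybenzaldehyde | COc1cc(Br)cc(C=O)c1Oc1cc(OC)c(OC)c(OC)c1OCc1ccccc1 | intermediate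
18 | 2-[2-(benzyloxy)-3,4,5-trimethoxyphenoxy]-5-bromo-3-methoxyphenyl formate | COc1cc(Br)cc(OC=O)c1Oc1cc(OC)c(OC)c(OC)c1OCc1ccccc1 | intermediate
19 | 2-[2-(benzyloxy)-3,4,5-trimethoxyphenoxy]-5-bromo-3-methoxyphenol | COc1cc(Br)cc(O)c1Oc1cc(OC)c(OC)c(OC)c1OCc1ccccc1 | intermediate
20 | 2-(benzyloxy)-1-(4-bromo-2,6-dimethoxyphenoxy)-3,4,5-trimethoxybenzene | COc1cc(Br)cc(OC)c1Oc1cc(OC)c(OC)c(OC)c1OCc1ccccc1 | intermediate
21 | 6-(4-bromo-2,6-dimethoxyphenoxy)-2,3,4-trimethoxyphenol | COc1cc(Br)cc(OC)c1Oc1cc(OC)c(OC)c(OC)c1O | intermediate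
22 | 3,4,5-trimethoxyphenol | COc1cc(O)cc(OC)c1OC | starting material
23 | 4-[6-(4-bromo-2,6-dimethoxyphenoxy)-2,3,4-trimethoxyphenoxy]-2-fluoro-6-methoxybenzaldehyde | COc1cc(Br)cc(OC)c1Oc1cc(OC)c(OC)c(OC)c1Oc1cc(F)c(C=O)c(OC)c1 | intermediate
24 | 4-[6-(4-bromo-2,6-dimethoxyphenoxy)-2,3,4-trimethoxyphenoxy]-2-methoxy-6-(3,4,5-trimethoxyphenoxy)benzaldehyde | COc1cc(Br)cc(OC)c1Oc1cc(OC)c(OC)c(OC)c1Oc1cc(OC)c(C=O)c(Oc2cc(OC)c(OC)c(OC)c2)c1 | intermediate
25 | 4-[6-(4-bromo-2,6-dimethoxyphenoxy)-2,3,4-trimethoxyphenoxy]-2-methoxy-6-(3,4,5-trimethoxyphenoxy)phenyl formate | COc1cc(Br)cc(OC)c1Oc1cc(OC)c(OC)c(OC)c1Oc1cc(OC)c(OC=O)c(Oc2cc(OC)c(OC)c(OC)c2)c1 | intermediate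
26 | 4-[6-(4-bromo-2,6-dimethoxyphenoxy)-2,3,4-trimethoxyphenoxy]-2-methoxy-6-(3,4,5-trimethoxyphenoxy)phenol | COc1cc(Br)cc(OC)c1Oc1cc(OC)c(OC)c(OC)c1Oc1cc(OC)c(O)c(Oc2cc(OC)c(OC)c(OC)c2)c1 | intermediate
27 | 1-(4-bromo-2,6-dimethoxyphenoxy)-2-[3,4-dimethoxy-5-(3,4,5-trimethoxyphenoxy)phenoxy]-3,4,5-trimethoxybenzene | COc1cc(Br)cc(OC)c1Oc1cc(OC)c(OC)c(OC)c1Oc1cc(OC)c(OC)c(Oc2cc(OC)c(OC)c(OC)c2)c1 | intermediate
28 | octadecamethyl ether of the target | COc1cc(OC)c(Oc2cc(OC)c(OC)c(Oc3cc(OC)c(OC)c(OC)c3Oc3cc(OC)c(Oc4cc(OC)c(OC)c(OC)c4Oc4cc(OC)c(OC)c(Oc5cc(OC)c(OC)c(OC)c5)c4)c(OC)c3)c2)c(OC)c1 | intermediate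
29 | CNP0137585.0 | Oc1cc(O)c(Oc2cc(O)c(O)c(Oc3cc(O)c(O)c(O)c3Oc3cc(O)c(Oc4cc(O)c(O)c(O)c4Oc4cc(O)c(O)c(Oc5cc(O)c(O)c(O)c5)c4)c(O)c3)c2)c(O)c1 | target

**Step count**

Total step count: 17. Longest linear sequence: 12 steps (steps 1–3, then 9–17).

**Steps most likely to fail**

1. Step 4. The site order may erode: the ring A phenoxide may attack the ortho fluorine as well, one phenoxide may substitute twice, or the para aryloxy group may exchange with the second phenoxide during the hot stage. The fallback gives each ether carbon of ring B its own mechanism; it sets out from 5 and 6 and comes back at 9. Purchased 4-bromo-2,6-difluorobenzaldehyde F1 would be treated with one equivalent of NaOMe (MeOH/THF, 0 °C) to give 4-bromo-2-fluoro-6-methoxybenzaldehyde F2. SNAr of 5 at its only fluorine (K2CO3, DMF, 80 °C) would give 2-[2-(benzyloxy)-3,4,5-trimethoxyphenoxy]-4-bromo-6-methoxybenzaldehyde F3. Ullmann coupling of the unhindered para bromide of F3 with 6 (CuI, picolinic acid, K3PO4, DMSO, 90 °C) would then deliver 9.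

2. Step 16. Oxidative addition of the electron-rich bromide and C–O bond formation from the crowded copper phenoxide may be slow, so that 27 is reduced to the arene or both partners are recovered. The fallback turns the union into an oxidative coupling; it sets out from 27 and 13 and comes back at 28. Bromine–lithium exchange on 27 (n-BuLi, THF, −78 °C) would give the ring D aryllithium F4, which is trapped with B(OiPr)3 and hydrolysed (aq. HCl) to the ring D boronic acid F5. Chan–Lam–Evans coupling of F5 with 13 (Cu(OAc)2, pyridine, 4 Å molecular sieves, CH2Cl2, air, rt) would give 28.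

3. Step 17. The eighteen-fold ether cleavage may stall at partly methylated products, and the pyrogallol-type rings may oxidise in air during isolation. The fallback isolates the product through a stable derivative; it sets out from 28 and comes back at 29. After treatment of 28 with BBr3 and evaporation, the crude polyphenol would be acetylated directly (Ac2O, pyridine, rt) to the octadecaacetate F6, which can be chromatographed on silica and separated from under-demethylated material. Acid-catalysed methanolysis of F6 (HCl generated from AcCl in MeOH, rt, argon) would then release 29.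

**Further compounds**

F1 | step 4 | 4-bromo-2,6-difluorobenzaldehyde (purchased) | O=Cc1c(F)cc(Br)cc1F
F2 | step 4 | 4-bromo-2-fluoro-6-methoxybenzaldehyde | COc1cc(Br)cc(F)c1C=O
F3 | step 4 | 2-[2-(benzyloxy)-3,4,5-trimethoxyphenoxy]-4-bromo-6-methoxybenzaldehyde | COc1cc(Br)cc(Oc2cc(OC)c(OC)c(OC)c2OCc2ccccc2)c1C=O
F4 | step 16 | ring D aryllithium from 27 | COc1cc([Li])cc(OC)c1Oc1cc(OC)c(OC)c(OC)c1Oc1cc(OC)c(OC)c(Oc2cc(OC)c(OC)c(OC)c2)c1
F5 | step 16 | ring D boronic acid from 27 | COc1cc(B(O)O)cc(OC)c1Oc1cc(OC)c(OC)c(OC)c1Oc1cc(OC)c(OC)c(Oc2cc(OC)c(OC)c(OC)c2)c1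
F6 | step 17 | octadecaacetate of 29 | CC(=O)Oc1cc(OC(C)=O)c(Oc2cc(OC(C)=O)c(OC(C)=O)c(Oc3cc(OC(C)=O)c(OC(C)=O)c(OC(C)=O)c3Oc3cc(OC(C)=O)c(Oc4cc(OC(C)=O)c(OC(C)=O)c(OC(C)=O)c4Oc4cc(OC(C)=O)c(OC(C)=O)c(Oc5cc(OC(C)=O)c(OC(C)=O)c(OC(C)=O)c5)c4)c(OC(C)=O)c3)c2)c(OC(C)=O)c1
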